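A direct plan would join ring A to ring B through carbon and turn that carbon into the inner depside afterwards: aryl Grignard reagent A1 of ring A would add to ring B aldehyde A2, which already carries the protected ring C ester, and carbinol oxidation, ketal hydrolysis and carbonate formation would give diaryl ketone A3.
Baeyer–Villiger oxidation of A3 with CF3CO3H would give protected tridepside A4, and hydrogenolysis would give the target.
The peracid oxygen insertion into A3 would be the weakest step: the carbonyl lies between two ortho benzyloxy groups, the ring that must migrate also carries a para ester, and a strongly electrophilic peracid meets two electron-rich benzyloxyarenes at the latest and most costly stage.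
The halogen–magnesium exchange and addition would be weak as well: a hindered aryl Grignard reagent that holds a benzyl ester would have to choose the aldehyde over an activated aryl ester in the same molecule.
The run of carbinol oxidation, ketal hydrolysis and bis-carbonate formation would build no bond of the target, would serve only to tune migratory aptitude, and would free a catechol next to the galloyl ester, which invites acyl shift.

Retrosynthetic overview
Feature used: ring A is a 2-acyloxyresorcinol. Its C4–O (the inner depside oxygen) lies between the free C3–OH and C5–OH and para to C1–CO2H, so its dihydro form is a 4-acyloxy-3,5-dioxocyclohexane-1-carboxylate in which C4 is the only carbon between two carbonyls.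
Key disconnections: ring A is traced back (retro-dehydrogenation) to that non-aromatic dione; its C4–O bond comes from carbene O–H insertion of the acid of the B–C fragment into benzyl 4-diazo-3,5-dioxocyclohexane-1-carboxylate; the outer depside comes from acylation of the single free phenol of ketal-protected 3,4,5-trihydroxybenzaldehyde.
Ring order: rings C and B enter as arenes; ring A is the last ring to become aromatic, after the fragments are joined, much as the gallate ring arises in nature by dehydrogenation of a non-aromatic keto acid.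
The design needs no carbon–carbon bond that is later oxidised to C–O (no aryl Grignard reagent, no peracid), no acylation of a phenol flanked by two ortho substituents, no protecting group on the ring A phenols and no protecting group exchange on ring B.
Key step: step 7

Remark: the target has no stereocentre; the two non-aromatic ring A intermediates of steps 6 and 7 each hold one formally stereogenic ring carbon (C1), would form as racemates, and lose it on aromatisation. The three starting materials are taken as commercial.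

Step 1
Reactants: 1 3,5-dioxocyclohexane-1-carboxylic acid
Product: 2 4-diazo-3,5-dioxocyclohexane-1-carboxylic acid
Conditions: 4-AcNHC6H4SO2N3, Et3N (2.5 equiv), MeCN, 0 °C → rt; acidify, extract
Reagents that add atoms: 4-acetamidobenzenesulfonyl azide, CC(=O)Nc1ccc(cc1)S(=O)(=O)N=[N+]=[N-]
Why: Regitz diazo transfer to the doubly activated methylene of a cyclic 1,3-diketone should run at room temperature with the carboxylate as a spectator, and it marks C4, the future depside carbon of ring A, as the only functionalised position.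

Step 2
Reactants: 2 4-diazo-3,5-dioxocyclohexane-1-carboxylic acid
Product: 3 benzyl 4-diazo-3,5-dioxocyclohexane-1-carboxylate
Conditions: BnBr, KHCO3, DMF, rt
Reagents that add atoms: benzyl bromide, BrCc1ccccc1
Why: SN2 O-alkylation of the carboxylate should be clean because the diazo group occupies the carbon between the two carbonyls, so the dione can no longer be benzylated on carbon or on oxygen and the carboxylate is the only nucleophile.

Step 3
Reactants: 4 3,4,5-trihydroxybenzaldehyde
Product: 5 7-hydroxy-2,2-diphenyl-1,3-benzodioxole-5-carbaldehyde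
Conditions: Ph2CCl2, Ph2O, 175 °C
Reagents that add atoms: dichlorodiphenylmethane, ClC(Cl)(c1ccccc1)c1ccccc1
Why: Thermal ketalisation of a vicinal diphenol with a gem-dichloride can only bridge two neighbouring oxygens, so the symmetric triol should give one five-membered ketal and leave exactly one phenol, the future O3 of ring B, free.

Step 4
Reactants: 5 7-hydroxy-2,2-diphenyl-1,3-benzodioxole-5-carbaldehyde; 6 3,4,5-tris(benzyloxy)benzoic acid
Product: 7 6-formyl-2,2-diphenyl-1,3-benzodioxol-4-yl 3,4,5-tris(benzyloxy)benzoate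
Conditions: DIC, DMAP (cat.), CH2Cl2, 0 °C → rt
Reagents that add atoms: none
Why: Steglich esterification of the only free phenol with the ring C acid should fix the outer depside on O3 of ring B without a regiochemical choice, with aldehyde and ketal as spectators.

Step 5
Reactants: 7 6-formyl-2,2-diphenyl-1,3-benzodioxol-4-yl 3,4,5-tris(benzyloxy)benzoate
Product: 8 2,2-diphenyl-7-{[3,4,5-tris(benzyloxy)benzoyl]oxy}-1,3-benzodioxole-5-carboxylic acid
Conditions: NaClO2, NaH2PO4, 2-methyl-2-butene, THF/t-BuOH/H2O, 0 °C → rt
Reagents that add atoms: sodium chlorite, [Na+].[O-]Cl=O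
Why: Pinnick oxidation should convert the aryl aldehyde into the acid in a weakly acidic buffer that leaves the ketal, the benzyl ethers and the aryl ester untouched, while the alkene traps the hypochlorous acid before it can chlorinate the electron-rich rings.

Step 6
Reactants: 8 2,2-diphenyl-7-{[3,4,5-tris(benzyloxy)benzoyl]oxy}-1,3-benzodioxole-5-carboxylic acid; 3 benzyl 4-diazo-3,5-dioxocyclohexane-1-carboxylate
Product: 9 benzyl 4-[(2,2-diphenyl-7-{[3,4,5-tris(benzyloxy)benzoyl]oxy}-1,3-benzodioxole-5-carbonyl)oxy]-3-hydroxy-5-oxocyclohex-3-ene-1-carboxylate (enol form of the 4-acyloxy-3,5-dione, racemic)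
Conditions: Rh2(OAc)4 (2 mol%), PhF, 80 °C, 3 added slowly to 8 (1.2 equiv)
Reagents that add atoms: none
Why: Rhodium carbenoid O–H insertion should let the electrophilic carbenoid of the 2-diazo-1,3-dione be captured by the carboxylic acid of 8, the only O–H donor present, so that the inner depside oxygen is delivered to C4, the single carbon between the two carbonyls, without acylation of a phenol flanked by two ortho substituents, and the product enolises so that no stereocentre is fixed.

Step 7
Reactants: 9 benzyl 4-[(2,2-diphenyl-7-{[3,4,5-tris(benzyloxy)benzoyl]oxy}-1,3-benzodioxole-5-carbonyl)oxy]-3-hydroxy-5-oxocyclohex-3-ene-1-carboxylate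
Product: 12 benzyl 4-[(2,2-diphenyl-7-{[3,4,5-tris(benzyloxy)benzoyl]oxy}-1,3-benzodioxole-5-carbonyl)oxy]-3,5-dihydroxybenzoate, via bis(trimethylsilyl) dienol ether 10 (not isolated), via aryl bis(trimethylsilyl) ether 11 (not isolated)
Conditions: TMSOTf (2.3 equiv), Et3N (2.6 equiv), CH2Cl2, 0 °C → rt; evaporate; DDQ (1.1 equiv), CH2Cl2, 0 °C → rt; aq citric acid, THF, 0 °C
Reagents that add atoms: none
Why: O-silylation of the enol of 9 and soft enolisation of the remaining ketone toward C6 should give the conjugated 3,5-bis(silyloxy)cyclohexa-3,5-diene 10, from which DDQ removes a hydride and a proton at the two sp3 carbons C1 and C2 so that the carbocycle becomes benzene ring A (11), and aqueous acid then frees the two phenols. The closest known reaction types are the dehydrogenation of cyclohexane-1,3-diones to resorcinols and the DDQ aromatisation of silyloxycyclohexadienes. No ring is closed: the six-membered carbocycle that entered as the dione is converted into the arene, so ring A is the last ring of the target to become aromatic, and no stereocentre is formed because C1 of 9 and 10 becomes sp2. Three selectivities are needed: enolisation must go to C2 or C6, which is secured because C4 carries no hydrogen in the enol form; the ester must stay on O4, which is secured because in the anion of 9 the acyl group sits on the less acidic oxygen and in 10 both neighbouring oxygens are silylated; and DDQ must attack only the dihydroarene, which is by far the most electron-rich π system and the only one that gains aromaticity. The step unveils the free C3–OH and C5–OH on both sides of the para-depside without any protecting group on ring A.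

Step 8
Reactants: 12 benzyl 4-[(2,2-diphenyl-7-{[3,4,5-tris(benzyloxy)benzoyl]oxy}-1,3-benzodioxole-5-carbonyl)oxy]-3,5-dihydroxybenzoate
Product: 13 4-{3,4-dihydroxy-5-[(3,4,5-trihydroxybenzoyl)oxy]benzoyloxy}-3,5-dihydroxybenzoic acid (target)
Conditions: H2 (1 atm), Pd(OH)2/C, THF, rt; filter under N2, concentrate below 30 °C
Reagents that add atoms: none
Why: Catalytic hydrogenolysis should cleave the benzyl ester, the three benzyl ethers and the diphenylmethylene ketal in one operation in a neutral aprotic medium, which avoids the base- or alcohol-induced shift and solvolysis of the para-depside that lies between two free phenols.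

Compound list
1 | 3,5-dioxocyclohexane-1-carboxylic acid | O=C(O)C1CC(=O)CC(=O)C1 | starting material
2 | 4-diazo-3,5-dioxocyclohexane-1-carboxylic acid | O=C(O)C1CC(=O)C(=[N+]=[N-])C(=O)C1 | intermediate
3 | benzyl 4-diazo-3,5-dioxocyclohexane-1-carboxylate | O=C(OCc1ccccc1)C1CC(=O)C(=[N+]=[N-])C(=O)C1 | intermediate
4 | 3,4,5-trihydroxybenzaldehyde | O=Cc1cc(O)c(O)c(O)c1 | starting material
5 | 7-hydroxy-2,2-diphenyl-1,3-benzodioxole-5-carbaldehyde | O=Cc1cc(O)c2OC(c3ccccc3)(c3ccccc3)Oc2c1 | intermediate
6 | 3,4,5-tris(benzyloxy)benzoic acid | O=C(O)c1cc(OCc2ccccc2)c(OCc2ccccc2)c(OCc2ccccc2)c1 | starting material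
7 | 6-formyl-2,2-diphenyl-1,3-benzodioxol-4-yl 3,4,5-tris(benzyloxy)benzoate | O=Cc1cc(OC(=O)c2cc(OCc3ccccc3)c(OCc3ccccc3)c(OCc3ccccc3)c2)c2OC(c3ccccc3)(c3ccccc3)Oc2c1 | intermediate
8 | 2,2-diphenyl-7-{[3,4,5-tris(benzyloxy)benzoyl]oxy}-1,3-benzodioxole-5-carboxylic acid | O=C(O)c1cc(OC(=O)c2cc(OCc3ccccc3)c(OCc3ccccc3)c(OCc3ccccc3)c2)c2OC(c3ccccc3)(c3ccccc3)Oc2c1 | intermediate
9 | benzyl 4-[(2,2-diphenyl-7-{[3,4,5-tris(benzyloxy)benzoyl]oxy}-1,3-benzodioxole-5-carbonyl)oxy]-3-hydroxy-5-oxocyclohex-3-ene-1-carboxylate (racemic; enol form) | O=C(OCc1ccccc1)C1CC(O)=C(OC(=O)c2cc(OC(=O)c3cc(OCc4ccccc4)c(OCc4ccccc4)c(OCc4ccccc4)c3)c3OC(c4ccccc4)(c4ccccc4)Oc3c2)C(=O)C1 | intermediate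
10 | benzyl 4-[(2,2-diphenyl-7-{[3,4,5-tris(benzyloxy)benzoyl]oxy}-1,3-benzodioxole-5-carbonyl)oxy]-3,5-bis(trimethylsilyloxy)cyclohexa-3,5-diene-1-carboxylate (racemic; not isolated) | O=C(OCc1ccccc1)C1CC(O[Si](C)(C)C)=C(OC(=O)c2cc(OC(=O)c3cc(OCc4ccccc4)c(OCc4ccccc4)c(OCc4ccccc4)c3)c3OC(c4ccccc4)(c4ccccc4)Oc3c2)C(O[Si](C)(C)C)=C1 | intermediate
11 | benzyl 4-[(2,2-diphenyl-7-{[3,4,5-tris(benzyloxy)benzoyl]oxy}-1,3-benzodioxole-5-carbonyl)oxy]-3,5-bis(trimethylsilyloxy)benzoate (not isolated) | O=C(OCc1ccccc1)c1cc(O[Si](C)(C)C)c(OC(=O)c2cc(OC(=O)c3cc(OCc4ccccc4)c(OCc4ccccc4)c(OCc4ccccc4)c3)c3OC(c4ccccc4)(c4ccccc4)Oc3c2)c(O[Si](C)(C)C)c1 | intermediate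
12 | benzyl 4-[(2,2-diphenyl-7-{[3,4,5-tris(benzyloxy)benzoyl]oxy}-1,3-benzodioxole-5-carbonyl)oxy]-3,5-dihydroxybenzoate | O=C(OCc1ccccc1)c1cc(O)c(OC(=O)c2cc(OC(=O)c3cc(OCc4ccccc4)c(OCc4ccccc4)c(OCc4ccccc4)c3)c3OC(c4ccccc4)(c4ccccc4)Oc3c2)c(O)c1 | intermediate
13 | 4-{3,4-dihydroxy-5-[(3,4,5-trihydroxybenzoyl)oxy]benzoyloxy}-3,5-dihydroxybenzoic acid | O=C(O)c1cc(O)c(OC(=O)c2cc(O)c(O)c(OC(=O)c3cc(O)c(O)c(O)c3)c2)c(O)c1 | target

Total step count: 8
Longest linear sequence: 6 steps (steps 3, 4, 5, 6, 7 and 8, from 4 to 13)

Steps most likely to fail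

Step 7 (key step). The second enol silylation may stay incomplete, the amine base may cause loss or shift of the ester, or DDQ may attack benzylic ether positions, so that the dione ring aromatises only in part. The fallback would set out from acid 8 and use a ring A that is aromatic from the start. Its ring A building block would be commercial 4-bromo-3,5-dihydroxybenzoic acid F1, and perbenzylation of F1 (BnBr, K2CO3, DMF) would give benzyl 3,5-bis(benzyloxy)-4-bromobenzoate F2. Bromine–magnesium exchange of F2 (iPrMgCl·LiCl, THF, −15 °C), borylation with B(OMe)3 and oxidation (H2O2, AcOH) would give benzyl 3,5-bis(benzyloxy)-4-hydroxybenzoate F3. Steglich esterification of 8 with F3 (DIC, DMAP, CH2Cl2) would give benzyl 3,5-bis(benzyloxy)-4-[(2,2-diphenyl-7-{[3,4,5-tris(benzyloxy)benzoyl]oxy}-1,3-benzodioxole-5-carbonyl)oxy]benzoate F4, and hydrogenolysis of F4 (H2, Pd(OH)2/C, THF) would come back to the route at target 13.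

Step 6. The carbenoid may be diverted by Wolff ring contraction, by ylide formation at ether oxygens, by attack on the electron-rich arenes or by a second insertion into the acidic enol O–H of the product. The fallback would take the complex fragment out of the carbene step and set out from diazo ester 3 and acid 8. Decomposition of 3 with Rh2(OAc)4 in PhF at 80 °C with water in excess would give benzyl 3,4-dihydroxy-5-oxocyclohex-3-ene-1-carboxylate F5. Acyl transfer from 8 to F5 (DIC, DMAP, CH2Cl2) should settle, through DMAP-mediated equilibration, on the oxygen between the two carbonyls, which leaves the acidic vinylogous acid free, and would come back to the route at 9.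

Step 8. Cleavage of the diphenylmethylene ketal may be slow, and long exposure of the freed para-depside to the catalyst and to traces of acid or base may let the ester shift from O4 to O3 of ring A. The fallback would remove the ketal by another mechanism and set out from 12. Hydrolysis with TFA/H2O (9:1) in CH2Cl2 at 0 °C would give benzyl 4-[(3,4-dihydroxy-5-{[3,4,5-tris(benzyloxy)benzoyl]oxy}benzoyl)oxy]-3,5-dihydroxybenzoate F6, and a short hydrogenolysis of the four benzyl groups of F6 (H2, Pd/C, THF) would come back to the route at 13.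

Further compounds
F1 | step 7 | 4-bromo-3,5-dihydroxybenzoic acid (purchased) | O=C(O)c1cc(O)c(Br)c(O)c1
F2 | step 7 | benzyl 3,5-bis(benzyloxy)-4-bromobenzoate | O=C(OCc1ccccc1)c1cc(OCc2ccccc2)c(Br)c(OCc2ccccc2)c1
F3 | step 7 | benzyl 3,5-bis(benzyloxy)-4-hydroxybenzoate | O=C(OCc1ccccc1)c1cc(OCc2ccccc2)c(O)c(OCc2ccccc2)c1
F4 | step 7 | benzyl 3,5-bis(benzyloxy)-4-[(2,2-diphenyl-7-{[3,4,5-tris(benzyloxy)benzoyl]oxy}-1,3-benzodioxole-5-carbonyl)oxy]benzoate | O=C(OCc1ccccc1)c1cc(OCc2ccccc2)c(OC(=O)c2cc(OC(=O)c3cc(OCc4ccccc4)c(OCc4ccccc4)c(OCc4ccccc4)c3)c3OC(c4ccccc4)(c4ccccc4)Oc3c2)c(OCc2ccccc2)c1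
F5 | step 6 | benzyl 3,4-dihydroxy-5-oxocyclohex-3-ene-1-carboxylate | O=C(OCc1ccccc1)C1CC(O)=C(O)C(=O)C1
F6 | step 8 | benzyl 4-[(3,4-dihydroxy-5-{[3,4,5-tris(benzyloxy)benzoyl]oxy}benzoyl)oxy]-3,5-dihydroxybenzoate | O=C(OCc1ccccc1)c1cc(O)c(OC(=O)c2cc(O)c(O)c(OC(=O)c3cc(OCc4ccccc4)c(OCc4ccccc4)c(OCc4ccccc4)c3)c2)c(O)c1
A1 | direct plan | [2,6-bis(benzyloxy)-4-(benzyloxycarbonyl)phenyl]magnesium chloride | O=C(OCc1ccccc1)c1cc(OCc2ccccc2)c([Mg]Cl)c(OCc2ccccc2)c1
A2 | direct plan | 6-formyl-2,2-diphenyl-1,3-benzodioxol-4-yl 3,4,5-tris(benzyloxy)benzoate | O=Cc1cc(OC(=O)c2cc(OCc3ccccc3)c(OCc3ccccc3)c(OCc3ccccc3)c2)c2OC(c3ccccc3)(c3ccccc3)Oc2c1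
A3 | direct plan | benzyl 3,5-bis(benzyloxy)-4-{3,4-bis(benzyloxycarbonyloxy)-5-[3,4,5-tris(benzyloxy)benzoyloxy]benzoyl}benzoate | O=C(OCc1ccccc1)c1cc(OCc2ccccc2)c(C(=O)c2cc(OC(=O)OCc3ccccc3)c(OC(=O)OCc3ccccc3)c(OC(=O)c3cc(OCc4ccccc4)c(OCc4ccccc4)c(OCc4ccccc4)c3)c2)c(OCc2ccccc2)c1
A4 | direct plan | benzyl 3,5-bis(benzyloxy)-4-{3,4-bis(benzyloxycarbonyloxy)-5-[3,4,5-tris(benzyloxy)benzoyloxy]benzoyloxy}benzoate | O=C(OCc1ccccc1)c1cc(OCc2ccccc2)c(OC(=O)c2cc(OC(=O)OCc3ccccc3)c(OC(=O)OCc3ccccc3)c(OC(=O)c3cc(OCc4ccccc4)c(OCc4ccccc4)c(OCc4ccccc4)c3)c2)c(OCc2ccccc2)c1
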